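## Retrosynthetic overview

1. Kazinol B ⇒ olefin cross-metathesis (allyl → prenyl) on the 2'-allyl diphenol **14**, after MOM removal.
2. **13** ⇒ one-pot double aromatic Claisen of **12**: the 4'-O-(1,1-dimethylpropargyl) ether gives the 2,2-dimethylpyran ring, and the 3'-O-allyl ether gives 2'-allyl/3'-OH.
3. **12** ⇒ O-propargylation of (S)-4'-hydroxyflavan **10**; **10** ⇒ new chiral-phosphoric-acid-catalysed, enantioconvergent dehydrative cyclisation of racemic diol **9** through a p-quinone methide (closes the chroman ring, sets C2).
4. **9** ⇒ aryllithium from bromide **7** (from 2-allyloxyphenol) + lactol **4** (from umbelliferone).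
5. Ring order: both benzene rings are purchased → flavan pyran ring (step 8) → dimethylpyran ring (step 10).

Assumptions:
- The target stereocentre is (2S), as read from the SMILES.
- (R)-TRIP is written as the catalyst giving (S); the sense of induction must be assigned experimentally, and the (S)-catalyst is used if it is opposite.
- 2-(Allyloxy)phenol is treated as commercial (otherwise one step from catechol and allyl bromide).
- Substrates and carbon building blocks are numbered; simple reagents (MOMCl, NBS, TBSCl) are given with SMILES in each step.

## Route

**Step 1**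
Reactants: **1** umbelliferone (7-hydroxycoumarin)
Product: **2** 7-(methoxymethoxy)-2H-chromen-2-one
Conditions: MOMCl, i-Pr2NEt, CH2Cl2, 0 °C → rt
Reagents that add atoms: chloromethyl methyl ether (MOMCl), COCCl
Why: Standard O-alkylation (MOM protection) of the only phenol; MOM is stable to every step before its planned removal in step 11.

**Step 2**
Reactants: **2**
Product: **3** 7-(methoxymethoxy)chroman-2-one
Conditions: H2 (3 atm), 10% Pd/C, EtOAc, 40 °C
Reagents that add atoms: none (H2 adds only hydrogen)
Why: Catalytic hydrogenation of the conjugated coumarin C3=C4 bond; the aryl MOM ether and lactone are inert in a non-nucleophilic solvent.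

**Step 3**
Reactants: **3**
Product: **4** rac-7-(methoxymethoxy)chroman-2-ol (lactol)
Conditions: DIBAL-H (1.1 equiv), CH2Cl2, −78 °C; Rochelle salt work-up
Reagents that add atoms: none
Why: Partial DIBAL reduction of a lactone stops at the stable six-membered lactol (a masked 3-arylpropanal) at −78 °C.

**Step 4**
Reactants: **5** 2-(allyloxy)phenol
Product: **6** 2-(allyloxy)-4-bromophenol
Conditions: NBS (1.0 equiv), MeCN, −10 → 0 °C, dark
Reagents that add atoms: N-bromosuccinimide, O=C1CCC(=O)N1Br
Why: Electrophilic aromatic bromination goes para to the free OH (the stronger director, as with guaiacol) and is much faster than ionic addition to the monosubstituted allyl alkene in dry MeCN.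

**Step 5**
Reactants: **6**
Product: **7** [2-(allyloxy)-4-bromophenoxy](tert-butyl)dimethylsilane
Conditions: TBSCl, imidazole, DMF, rt
Reagents that add atoms: tert-butyldimethylsilyl chloride, CC(C)(C)[Si](C)(C)Cl
Why: Routine phenol silylation; it masks the acidic OH for the organolithium step and is removable with fluoride without touching MOM or allyl.

**Step 6**
Reactants: **7** (1.4 equiv) and **4** (1.0 equiv)
Product: **8** rac-1-[3-(allyloxy)-4-(tert-butyldimethylsilyloxy)phenyl]-3-[2-hydroxy-4-(methoxymethoxy)phenyl]propan-1-ol
Conditions: **7**, n-BuLi, THF, −78 °C; then **4** pre-deprotonated with t-BuMgCl (1.0 equiv), −78 → 0 °C; NH4Cl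
Reagents that add atoms: none
Why: Br/Li exchange gives the aryllithium, which undergoes 1,2-addition to the ring-opened aldehyde form of the lactolate; the carbinol is deliberately racemic because step 8 is enantioconvergent.

**Step 7**
Reactants: **8**
Product: **9** rac-2-(allyloxy)-4-{1-hydroxy-3-[2-hydroxy-4-(methoxymethoxy)phenyl]propyl}phenol
Conditions: TBAF (1.1 equiv), AcOH (1.1 equiv), THF, 0 °C
Reagents that add atoms: none
Why: Buffered fluoride desilylation frees the 4'-OH needed for quinone methide formation; MOM, allyl and the benzylic alcohol are untouched at 0 °C.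

**Step 8 (key step)**
Reactants: **9**
Product: **10** (2S)-2-[3-(allyloxy)-4-hydroxyphenyl]-7-(methoxymethoxy)chromane
Conditions: (R)-TRIP (5 mol %), 5 Å MS, toluene (0.02 M), 0 °C → rt; stop at full conversion
Reagents that add atoms: none
Why: Proposed new method: the chiral phosphoric acid protonates the benzylic OH of the 4-hydroxybenzylic alcohol and the para-OH pushes out water to give a transient, catalyst-bound p-quinone methide (both alcohol enantiomers converge on this planar intermediate); the bifunctional phosphate holds the quinone methide carbonyl (P–OH) and the tethered A-ring phenol (P=O) so that 6-exo 1,6-oxa-conjugate addition occurs on one face, closing the chroman ring and setting C2 as (S), with rearomatisation as driving force and the product ether being far less basic than the alcohol so it does not re-ionise under kinetic control; the closest known reaction type is chiral-phosphoric-acid-catalysed intermolecular 1,6-addition to p-quinone methides generated in situ from p-hydroxybenzyl alcohols (and related o-quinone methide oxa-cyclisations), not yet shown as an intramolecular phenol addition giving a 2-arylchroman from an unhindered alkyl-substituted quinone methide.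

**Step 9**
Reactants: **10** and **11** 3-chloro-3-methylbut-1-yne
Product: **12** (2S)-2-{3-(allyloxy)-4-[(2-methylbut-3-yn-2-yl)oxy]phenyl}-7-(methoxymethoxy)chromane
Conditions: **11** (1.5 equiv), CuCl2·2H2O (1 mol %), DBU (1.3 equiv), MeCN, −10 → 0 °C, 2–4 h
Reagents that add atoms: 3-chloro-3-methylbut-1-yne, CC(C)(Cl)C#C
Why: Copper-catalysed propargylic etherification (via a copper acetylide/allenylidene electrophile) alkylates the only free phenol at low temperature, which also limits base-induced ring opening of the 4'-hydroxyflavan; once the 4'-O is capped, C2 is configurationally secure.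

**Step 10**
Reactants: **12**
Product: **13** 7-allyl-6-[(2S)-7-(methoxymethoxy)chroman-2-yl]-2,2-dimethyl-2H-chromen-8-ol
Conditions: PhNEt2 (0.05 M), Ar, 140 °C, 2 h; then 190 °C, 6 h
Reagents that add atoms: none
Why: Aromatic propargyl Claisen to the only free ortho carbon (C5'), then enolisation, [1,5]-H shift and oxa-6π electrocyclisation build the 2,2-dimethylpyran ring; at 190 °C the allyl ether undergoes aromatic Claisen rearrangement to its only free ortho carbon (C2'), releasing the 3'-OH, and the C2 stereocentre is not involved.

**Step 11**
Reactants: **13**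
Product: **14** 7-allyl-6-[(2S)-7-hydroxychroman-2-yl]-2,2-dimethyl-2H-chromen-8-ol
Conditions: 2 M HCl (aq), MeOH–THF, rt → 40 °C
Reagents that add atoms: none
Why: Acetal hydrolysis of the aryl MOM ether is done while the side chain is still a terminal allyl group (much harder to protonate than prenyl); the dimethylchromene and the 4'-O-alkyl flavan tolerate dilute methanolic HCl.

**Step 12**
Reactants: **14** and **15** 2-methylbut-2-ene
Product: **16** Kazinol B
Conditions: Grubbs II (5 mol %), 1,4-benzoquinone (10 mol %), 2-methylbut-2-ene/CH2Cl2 (1:1), 35 °C, 12 h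
Reagents that add atoms: 2-methylbut-2-ene, CC=C(C)C (delivers the =C(CH3)2 terminus; propene is lost)
Why: Olefin cross-metathesis of the terminal allyl group with excess 2-methylbut-2-ene gives the prenyl group under neutral conditions; free phenols are tolerated and the chromene alkene (cis-disubstituted, next to a quaternary carbon) is a spectator.

## Compound list

1 | umbelliferone (7-hydroxy-2H-chromen-2-one) | O=c1ccc2ccc(O)cc2o1 | starting material
2 | 7-(methoxymethoxy)-2H-chromen-2-one | COCOc1ccc2ccc(=O)oc2c1 | intermediate
3 | 7-(methoxymethoxy)chroman-2-one | COCOc1ccc2CCC(=O)Oc2c1 | intermediate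
4 | rac-7-(methoxymethoxy)chroman-2-ol | COCOc1ccc2CCC(O)Oc2c1 | intermediate
5 | 2-(allyloxy)phenol | C=CCOc1ccccc1O | starting material
6 | 2-(allyloxy)-4-bromophenol | C=CCOc1cc(Br)ccc1O | intermediate
7 | [2-(allyloxy)-4-bromophenoxy](tert-butyl)dimethylsilane | C=CCOc1cc(Br)ccc1O[Si](C)(C)C(C)(C)C | intermediate
8 | rac-1-[3-(allyloxy)-4-(TBS-oxy)phenyl]-3-[2-hydroxy-4-(methoxymethoxy)phenyl]propan-1-ol | C=CCOc1cc(C(O)CCc2ccc(OCOC)cc2O)ccc1O[Si](C)(C)C(C)(C)C | intermediate
9 | rac-2-(allyloxy)-4-{1-hydroxy-3-[2-hydroxy-4-(methoxymethoxy)phenyl]propyl}phenol | C=CCOc1cc(C(O)CCc2ccc(OCOC)cc2O)ccc1O | intermediate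
10 | (2S)-2-[3-(allyloxy)-4-hydroxyphenyl]-7-(methoxymethoxy)chromane | C=CCOc1cc([C@@H]2CCc3ccc(OCOC)cc3O2)ccc1O | intermediate
11 | 3-chloro-3-methylbut-1-yne | CC(C)(Cl)C#C | starting material
12 | (2S)-2-{3-(allyloxy)-4-[(2-methylbut-3-yn-2-yl)oxy]phenyl}-7-(methoxymethoxy)chromane | C=CCOc1cc([C@@H]2CCc3ccc(OCOC)cc3O2)ccc1OC(C)(C)C#C | intermediate
13 | 7-allyl-6-[(2S)-7-(methoxymethoxy)chroman-2-yl]-2,2-dimethyl-2H-chromen-8-ol | C=CCc1c([C@@H]2CCc3ccc(OCOC)cc3O2)cc2c(c1O)OC(C)(C)C=C2 | intermediate
14 | 7-allyl-6-[(2S)-7-hydroxychroman-2-yl]-2,2-dimethyl-2H-chromen-8-ol | C=CCc1c([C@@H]2CCc3ccc(O)cc3O2)cc2c(c1O)OC(C)(C)C=C2 | intermediate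
15 | 2-methylbut-2-ene | CC=C(C)C | starting material
16 | Kazinol B, (2S) | CC(C)=CCc1c([C@@H]2CCc3ccc(O)cc3O2)cc2c(c1O)OC(C)(C)C=C2 | target

## Summary

Total steps: 12.
Longest linear sequence: 10 (steps 1–3, 6–12 from umbelliferone).

Three steps most likely to fail:

1. **Step 8 (proposed new cyclisation).** Risks are low ee (uncatalysed SN1 background, E/Z quinone methide mixture), tautomerisation of the quinone methide to a 4-hydroxystyrene, oligomerisation, and slow acid-mediated racemisation of the product. Fallback (known chemistry): add the aryllithium from **7** to lactone **3** to give the aryl ketone, reduce it to the (R)-carbinol by CBS reduction with (S)-Me-CBS/BH3 (or Noyori transfer hydrogenation), close the ring by intramolecular Mitsunobu etherification with inversion to the (S)-flavan, then TBAF to rejoin the route at **10**.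

2. **Step 9 (propargylation of the 4'-hydroxyflavan under base).** The 4'-phenoxide can expel the A-ring aryloxide (retro-1,6-addition) and erode ee, and the tertiary alkylation is hindered by the ortho allyloxy group. Fallback: avoid phenoxide chemistry by building the pyran through C–C bond formation first. Condense **10** with 3-methylbut-2-enal under PhB(OH)2/AcOH (toluene, Dean–Stark), which gives ortho-specific condensation via an aryl boronate followed by oxa-6π electrocyclisation to the 8-allyloxy chromene. Then run the allyl Claisen alone at 190 °C to reach **13**.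

3. **Step 10 (one-pot double Claisen at 190 °C).** Risks are para (C6') allyl migration, because C2' is flanked by the chromanyl group, and thermal decomposition. Fallback: stop at 140 °C (chromene formed, allyl ether intact) and remove the allyl group with Pd(PPh3)4/morpholine. Convert the 3'-OH into its 1,1-dimethylallyl ether (Pd(PPh3)4, tert-butyl 2-methylbut-3-en-2-yl carbonate) and run the low-temperature aromatic Claisen (Eu(fod)3, 60 °C) to install the prenyl group directly. Then remove MOM; this path needs neither the 190 °C step nor the metathesis.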